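## Plan

- The target is 7-hydroxy-3,5,6,8,4'-pentamethoxyflavone (ring A is the benzo ring, ring C the pyranone, ring B the 4-methoxyphenyl group). It has no stereocentre.
- Retrosynthesis: the C7 oxygen is masked as a benzyl ether and the C8–OMe bond is removed. O1–C2 of ring C is then opened to a 2'-hydroxy-α-methoxychalcone, and finally O1–C8a and C4–C4a are cut together.
- Enabling feature: C8a and C4a are neighbouring ring A carbons that carry O1 and the C4 acyl carbon, so they can be the two termini of an aryne. The C5 methoxy group sits next to C4a. While C8 is kept as CH it is the only alkoxy group beside the triple bond, which fixes the direction of addition.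
- Forward: ring A is prepared from 2,3-dimethoxyphenol as an ortho-silylaryl triflate. Ring B with C2–C3–C4 comes from anisaldehyde and methyl methoxyacetate as an α-methoxycinnamic acid. The two are joined by aryne insertion into the acid C–O bond, ring C is closed and aromatised, C8 is oxygenated, and the benzyl group is removed.
- Stereochemistry: none has to be set. The Z alkene of the acid is the thermodynamic isomer and disappears when ring C forms.

Key step: step 9

Remark: positions in the ring A building blocks are also named by the flavone locants they become (C4a, C5, C6, C7, C8, C8a).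

## Route

Step 1
Reactants: 1 4-methoxybenzaldehyde; 2 methyl methoxyacetate
Product: 3 methyl (Z)-2-methoxy-3-(4-methoxyphenyl)acrylate
Conditions: NaOMe (1.5 equiv), MeOH, 0 °C to reflux
Reagents that add atoms: none
Why: Aldol (Claisen-type) condensation of the ester enolate with a non-enolisable aldehyde, followed by E1cB loss of water, should give the α-methoxycinnamate as the less crowded Z isomer (aryl trans to the ester), a geometry that has no consequence once ring C is formed.

Step 2
Reactants: 3 methyl (Z)-2-methoxy-3-(4-methoxyphenyl)acrylate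
Product: 4 (Z)-2-methoxy-3-(4-methoxyphenyl)acrylic acid
Conditions: NaOH, THF/MeOH/H2O, rt; then cold 1 M HCl
Reagents that add atoms: sodium hydroxide, [Na+].[OH-]
Why: This is an ordinary ester saponification; the acceptor-substituted enol ether is inert to base and should survive a brief, cold acidification.

Step 3
Reactants: 5 2,3-dimethoxyphenol
Product: 6 2,3-dimethoxy-1,4-benzoquinone
Conditions: (KSO3)2NO (2.2 equiv), KH2PO4, H2O/acetone, rt
Reagents that add atoms: potassium nitrosodisulfonate (KSO3)2NO, [K+].[K+].[O-]S(=O)(=O)N([O])S(=O)(=O)[O-]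
Why: In this Teuber oxidation the phenoxyl radical is trapped at its free para position by a second nitroxyl radical, and the adduct collapses to the para-quinone, which creates a symmetrical ring A precursor.

Step 4
Reactants: 6 2,3-dimethoxy-1,4-benzoquinone
Product: 7 2,3-dimethoxybenzene-1,4-diol
Conditions: Na2S2O4, H2O/EtOAc, rt
Reagents that add atoms: none
Why: Two-phase dithionite reduction of a quinone to its hydroquinone is fast and touches no other group.

Step 5
Reactants: 7 2,3-dimethoxybenzene-1,4-diol; 8 benzyl bromide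
Product: 9 4-(benzyloxy)-2,3-dimethoxyphenol
Conditions: K2CO3 (1.0 equiv), 8 (0.9 equiv), DMF, rt, under Ar
Reagents that add atoms: none
Why: In this Williamson etherification the two hydroxyl groups of 7 are related by symmetry, so mono-alkylation can give only one product, and a deficit of 8 limits the separable bis-ether.

Step 6
Reactants: 9 4-(benzyloxy)-2,3-dimethoxyphenol
Product: 10 4-(benzyloxy)-6-bromo-2,3-dimethoxyphenol
Conditions: NBS (1.0 equiv), i-Pr2NH (10 mol %), CH2Cl2, −78 °C to 0 °C, dark
Reagents that add atoms: N-bromosuccinimide, O=C1CCC(=O)N1Br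
Why: Amine-catalysed electrophilic ortho-bromination of a phenol should go to the only free position ortho to the hydroxyl group (the future C8a), because the free OH activates more strongly than the benzyl ether, while anhydrous cold conditions suppress oxidation to the quinone.

Step 7
Reactants: 10 4-(benzyloxy)-6-bromo-2,3-dimethoxyphenol
Product: 11 [4-(benzyloxy)-6-bromo-2,3-dimethoxyphenoxy]trimethylsilane
Conditions: HMDS, THF, reflux; volatiles removed in vacuo
Reagents that add atoms: hexamethyldisilazane, C[Si](C)(C)N[Si](C)(C)C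
Why: O-silylation of a phenol with HMDS releases only ammonia, so the moisture-sensitive silyl ether can be used without chromatography.

Step 8
Reactants: 11 [4-(benzyloxy)-6-bromo-2,3-dimethoxyphenoxy]trimethylsilane
Product: 14 4-(benzyloxy)-2,3-dimethoxy-6-(trimethylsilyl)phenyl trifluoromethanesulfonate, via aryllithium 12 (not isolated), via lithium silylphenoxide 13 (not isolated)
Conditions: n-BuLi (1.1 equiv), THF, −78 °C; then Tf2O (1.2 equiv), −78 °C to 0 °C
Reagents that add atoms: trifluoromethanesulfonic anhydride, O=S(=O)(OS(=O)(=O)C(F)(F)F)C(F)(F)F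
Why: Bromine–lithium exchange is faster than any benzylic metalation at −78 °C, the retro-Brook 1,3 O-to-C silyl shift turns 12 into phenoxide 13, and O-triflation in the same flask is the standard entry to ortho-silylaryl triflates.

Step 9
Reactants: 14 4-(benzyloxy)-2,3-dimethoxy-6-(trimethylsilyl)phenyl trifluoromethanesulfonate; 4 (Z)-2-methoxy-3-(4-methoxyphenyl)acrylic acid
Product: 16 (Z)-1-[4-(benzyloxy)-6-hydroxy-2,3-dimethoxyphenyl]-2-methoxy-3-(4-methoxyphenyl)prop-2-en-1-one, via aryne 15 (not isolated)
Conditions: CsF (4 equiv), 14 in slight excess, THF (high dilution), 125 °C, sealed tube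
Reagents that add atoms: none
Why: Desilylation of 14 by fluoride with expulsion of triflate unmasks aryne 15, whose C4a≡C8a bond is distorted and polarised by the inductively withdrawing C5 methoxy group attached next to C4a. The caesium carboxylate of 4 should therefore bond through oxygen to the remote terminus C8a, leaving the negative charge on C4a, where the neighbouring C–O dipole stabilises it. This aryl anion then attacks the adjacent ester carbonyl through a four-membered array (4-exo-trig) that cannot persist, and C–O scission passes the acyl group from oxygen to carbon, so O1–C8a and C4–C4a arise in one operation and the ortho-acylphenoxide of 16 results; the closest known reaction type is the formal insertion of arynes into the C–O bond of carboxylic acids to give ortho-hydroxyaryl ketones. No ring remains closed and no stereocentre is formed, and the Z alkene is only a spectator. Two selectivities are needed: regiochemistry, secured because C8 is still CH and the triple bond thus has an alkoxy neighbour on one side only, and acyl migration in preference to proton capture by the aryl anion, which high dilution and high temperature favour. In the basic medium the open phenoxide should be the resting state, and any flavanone 17 arising from oxa-Michael closure is simply carried into step 10, where it converges on 18.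

Step 10
Reactants: 16 (Z)-1-[4-(benzyloxy)-6-hydroxy-2,3-dimethoxyphenyl]-2-methoxy-3-(4-methoxyphenyl)prop-2-en-1-one
Product: 18 7-(benzyloxy)-3,5,6-trimethoxy-2-(4-methoxyphenyl)-4H-chromen-4-one, via trans-3-methoxyflavanone 17 (not isolated)
Conditions: I2 (20 mol %), DMSO, 130 °C
Reagents that add atoms: none
Why: This is the standard I2/DMSO oxidative cyclisation of 2'-hydroxychalcones, in which the phenol closes ring C by 6-endo-trig oxa-Michael addition at C2 to give 17, the two transient stereocentres of 17 (trans favoured by equilibration at C3) are erased by C3 iodination and loss of HI, and DMSO reoxidises HI to I2.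

Step 11
Reactants: 18 7-(benzyloxy)-3,5,6-trimethoxy-2-(4-methoxyphenyl)-4H-chromen-4-one
Product: 19 7-(benzyloxy)-8-bromo-3,5,6-trimethoxy-2-(4-methoxyphenyl)-4H-chromen-4-one
Conditions: NBS (1.05 equiv), DMF, 0 °C to rt, dark
Reagents that add atoms: N-bromosuccinimide, O=C1CCC(=O)N1Br
Why: Electrophilic aromatic bromination should go to C8, the only free ring A position, which is ortho to O1 and the C7 oxygen and para to the C5 methoxy group, whereas ring B is deactivated by conjugation with the pyranone and ionic conditions in the dark spare the benzylic CH2.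

Step 12
Reactants: 19 7-(benzyloxy)-8-bromo-3,5,6-trimethoxy-2-(4-methoxyphenyl)-4H-chromen-4-one
Product: 20 7-(benzyloxy)-3,5,6,8-tetramethoxy-2-(4-methoxyphenyl)-4H-chromen-4-one
Conditions: NaOMe (10 equiv), CuBr (30 mol %), DMF/MeOH, 110 °C
Reagents that add atoms: sodium methoxide, [Na+].[O-]C
Why: Ullmann-type copper-catalysed C–O coupling of an aryl bromide with methoxide is the established way to convert bromoflavones into methoxyflavones, and the alkyl aryl ethers present are inert to methoxide.

Step 13
Reactants: 20 7-(benzyloxy)-3,5,6,8-tetramethoxy-2-(4-methoxyphenyl)-4H-chromen-4-one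
Product: 21 7-hydroxy-3,5,6,8-tetramethoxy-2-(4-methoxyphenyl)-4H-chromen-4-one
Conditions: H2 (1 atm), 10% Pd/C, EtOAc/MeOH, rt
Reagents that add atoms: none
Why: Catalytic hydrogenolysis cleaves only the benzyl aryl ether, since the tetrasubstituted C2=C3 bond of the pyranone and the methyl ethers are not reduced at atmospheric pressure.

## Compound list

1 | 4-methoxybenzaldehyde | COc1ccc(C=O)cc1 | starting material
2 | methyl methoxyacetate | COCC(=O)OC | starting material
3 | methyl (Z)-2-methoxy-3-(4-methoxyphenyl)acrylate | COc1ccc(/C=C(\OC)C(=O)OC)cc1 | intermediate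
4 | (Z)-2-methoxy-3-(4-methoxyphenyl)acrylic acid | COc1ccc(/C=C(\OC)C(=O)O)cc1 | intermediate
5 | 2,3-dimethoxyphenol | COc1cccc(O)c1OC | starting material
6 | 2,3-dimethoxy-1,4-benzoquinone | COC1=C(OC)C(=O)C=CC1=O | intermediate
7 | 2,3-dimethoxybenzene-1,4-diol | COc1c(O)ccc(O)c1OC | intermediate
8 | benzyl bromide | BrCc1ccccc1 | starting material
9 | 4-(benzyloxy)-2,3-dimethoxyphenol | COc1c(O)ccc(OCc2ccccc2)c1OC | intermediate
10 | 4-(benzyloxy)-6-bromo-2,3-dimethoxyphenol | COc1c(O)c(Br)cc(OCc2ccccc2)c1OC | intermediate
11 | [4-(benzyloxy)-6-bromo-2,3-dimethoxyphenoxy]trimethylsilane | COc1c(O[Si](C)(C)C)c(Br)cc(OCc2ccccc2)c1OC | intermediate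
12 | [5-(benzyloxy)-3,4-dimethoxy-2-(trimethylsilyloxy)phenyl]lithium | COc1c(O[Si](C)(C)C)c([Li])cc(OCc2ccccc2)c1OC | intermediate
13 | lithium 4-(benzyloxy)-2,3-dimethoxy-6-(trimethylsilyl)phenoxide | COc1c([O-])c([Si](C)(C)C)cc(OCc2ccccc2)c1OC.[Li+] | intermediate
14 | 4-(benzyloxy)-2,3-dimethoxy-6-(trimethylsilyl)phenyl trifluoromethanesulfonate | C[Si](C)(C)c1cc(OCc2ccccc2)c(OC)c(OC)c1OS(=O)(=O)C(F)(F)F | intermediate
15 | 5-(benzyloxy)-3,4-dimethoxy-1,2-didehydrobenzene (aryne) | COC1=C(OC)C(OCc2ccccc2)=CC#C1 | intermediate
16 | (Z)-1-[4-(benzyloxy)-6-hydroxy-2,3-dimethoxyphenyl]-2-methoxy-3-(4-methoxyphenyl)prop-2-en-1-one | COc1ccc(/C=C(\OC)C(=O)c2c(O)cc(OCc3ccccc3)c(OC)c2OC)cc1 | intermediate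
17 | trans-7-(benzyloxy)-3,5,6-trimethoxy-2-(4-methoxyphenyl)chroman-4-one (racemic, 2R,3R enantiomer drawn) | COc1ccc([C@@H]2[C@@H](OC)C(=O)c3c(OC)c(OC)c(OCc4ccccc4)cc3O2)cc1 | intermediate
18 | 7-(benzyloxy)-3,5,6-trimethoxy-2-(4-methoxyphenyl)-4H-chromen-4-one | COc1ccc(-c2oc3cc(OCc4ccccc4)c(OC)c(OC)c3c(=O)c2OC)cc1 | intermediate
19 | 7-(benzyloxy)-8-bromo-3,5,6-trimethoxy-2-(4-methoxyphenyl)-4H-chromen-4-one | COc1ccc(-c2oc3c(Br)c(OCc4ccccc4)c(OC)c(OC)c3c(=O)c2OC)cc1 | intermediate
20 | 7-(benzyloxy)-3,5,6,8-tetramethoxy-2-(4-methoxyphenyl)-4H-chromen-4-one | COc1ccc(-c2oc3c(OC)c(OCc4ccccc4)c(OC)c(OC)c3c(=O)c2OC)cc1 | intermediate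
21 | 7-hydroxy-3,5,6,8-tetramethoxy-2-(4-methoxyphenyl)-4H-chromen-4-one | COc1ccc(-c2oc3c(OC)c(O)c(OC)c(OC)c3c(=O)c2OC)cc1 | target

## Step count and risks

Total step count: 13.
Longest linear sequence: 11 steps (steps 3 to 13, from 5).

**Step 9.**
- Risk: the aryl anion at C4a is crowded by the C5 methoxy group. It may take up a proton faster than it attacks the cross-conjugated, donor-substituted acyl group, so that mere O-arylation of the acid results. The aryne may also be consumed by the enol ether double bond or by the product phenoxide.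
- Fallback: it sets out from 14 and returns at 16.
  - Aryne 15 is generated with CsF in DMF. The formyl C=O of the solvent adds across the triple bond with the same methoxy-controlled orientation, and no acid proton competes (the known π-insertion of arynes into formamides).
  - Aqueous hydrolysis should then give 4-(benzyloxy)-6-hydroxy-2,3-dimethoxybenzaldehyde F1.
  - Protection with MOMCl and i-Pr2NEt gives 4-(benzyloxy)-2,3-dimethoxy-6-(methoxymethoxy)benzaldehyde F2.
  - Addition of methoxymethyllithium (Bu3SnCH2OMe, n-BuLi, THF, −78 °C) gives racemic 1-[4-(benzyloxy)-2,3-dimethoxy-6-(methoxymethoxy)phenyl]-2-methoxyethan-1-ol F3.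
  - Dess–Martin oxidation gives 1-[4-(benzyloxy)-2,3-dimethoxy-6-(methoxymethoxy)phenyl]-2-methoxyethan-1-one F4.
  - Claisen–Schmidt condensation with 1 (KOH, EtOH) gives (Z)-1-[4-(benzyloxy)-2,3-dimethoxy-6-(methoxymethoxy)phenyl]-2-methoxy-3-(4-methoxyphenyl)prop-2-en-1-one F5.
  - Dilute HCl in MeOH frees the phenol to give 16.

**Step 12.**
- Risk: hydrodebromination at the doubly flanked C8 position, and opening of ring C by methoxide attack at C2 at 110 °C.
- Fallback: it sets out from 19 and returns at 20, and it replaces the hot alkoxide by a boron-based oxygenation.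
  - Miyaura borylation (B2pin2, Pd(dppf)Cl2, KOAc, dioxane, 90 °C) gives 7-(benzyloxy)-3,5,6-trimethoxy-2-(4-methoxyphenyl)-8-(4,4,5,5-tetramethyl-1,3,2-dioxaborolan-2-yl)-4H-chromen-4-one F6.
  - Mild oxidation (NaBO3·4H2O, THF/H2O, rt) gives 7-(benzyloxy)-8-hydroxy-3,5,6-trimethoxy-2-(4-methoxyphenyl)-4H-chromen-4-one F7.
  - O-methylation (MeI, K2CO3, acetone) delivers 20.

**Step 10.**
- Risk: acid released in the iodine cycle may hydrolyse the enol ether before closure, or cleave the C5 methyl or C7 benzyl ether at 130 °C. Dehydrogenation at the tertiary C3 position may also stall.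
- Fallback: it sets out from 16 and returns at 18, with ring closure and oxidation carried out separately.
  - NaOAc in refluxing EtOH closes ring C under nearly neutral conditions, and flavanone 17 is isolated.
  - DDQ in refluxing dioxane then abstracts hydride from C2, which is benzylic to the 4-methoxyphenyl ring and α to O1. Loss of the C3 proton gives 18.
  - No compound outside the list is made.

## Further compounds

F1 | step 9 | 4-(benzyloxy)-6-hydroxy-2,3-dimethoxybenzaldehyde | COc1c(C=O)c(O)cc(OCc2ccccc2)c1OC
F2 | step 9 | 4-(benzyloxy)-2,3-dimethoxy-6-(methoxymethoxy)benzaldehyde | COCOc1cc(OCc2ccccc2)c(OC)c(OC)c1C=O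
F3 | step 9 | 1-[4-(benzyloxy)-2,3-dimethoxy-6-(methoxymethoxy)phenyl]-2-methoxyethan-1-ol (racemic) | COCOc1cc(OCc2ccccc2)c(OC)c(OC)c1C(O)COC
F4 | step 9 | 1-[4-(benzyloxy)-2,3-dimethoxy-6-(methoxymethoxy)phenyl]-2-methoxyethan-1-one | COCOc1cc(OCc2ccccc2)c(OC)c(OC)c1C(=O)COC
F5 | step 9 | (Z)-1-[4-(benzyloxy)-2,3-dimethoxy-6-(methoxymethoxy)phenyl]-2-methoxy-3-(4-methoxyphenyl)prop-2-en-1-one | COc1ccc(/C=C(\OC)C(=O)c2c(OCOC)cc(OCc3ccccc3)c(OC)c2OC)cc1
F6 | step 12 | 7-(benzyloxy)-3,5,6-trimethoxy-2-(4-methoxyphenyl)-8-(4,4,5,5-tetramethyl-1,3,2-dioxaborolan-2-yl)-4H-chromen-4-one | COc1ccc(-c2oc3c(B4OC(C)(C)C(C)(C)O4)c(OCc5ccccc5)c(OC)c(OC)c3c(=O)c2OC)cc1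
F7 | step 12 | 7-(benzyloxy)-8-hydroxy-3,5,6-trimethoxy-2-(4-methoxyphenyl)-4H-chromen-4-one | COc1ccc(-c2oc3c(O)c(OCc4ccccc4)c(OC)c(OC)c3c(=O)c2OC)cc1
F0 | step 10 | none | none
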